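**Retrosynthetic overview**
- **Feature:** ring A has one outstandingly electron-rich C–H carbon, C4a, with O1 ortho and O7 para to it. An ethynyl group on C2 brings its terminal carbon (the future C4) within bonding distance of C4a. Ring C (O1–C2–C3–C4–C4a–C8a) is therefore cut at C4–C4a.
- **Ring C and C2:** flavan ⇒ flav-3-ene ⇒ (R)-1-arylprop-2-ynyl aryl ether by gold-catalysed 6-endo hydroarylation. C2–O1 and the C2 stereocentre come from a racemic propargylic carbonate and a resorcinol monoether by copper–pybox etherification.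
- **Ring B alkenes come only after the hydrogenation:** ring D is built from O4' (1,1-dimethylpropargyl ether, thermal Claisen/electrocyclisation onto C5'). The C2' prenyl group then comes from O3' (1,1-dimethylallyl ether, aromatic Claisen).
- **Ring order and protection:** rings A and B are bought, ring C closes in step 6 and ring D in step 9. O4' is Bn (lost in the hydrogenation), O3' is MOM (an acetal cannot migrate to the neighbouring O4'), and O7 is TIPS (shields C8 and leaves with fluoride at the end, so no acid meets the ortho-prenylphenol).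

Key step: step 6

Numbering: flavan numbering is used. Ring A is C4a–C8a with O7, ring C is O1–C4, and ring B is C1'–C6' with O3' and O4'. Ring D is the dimethylpyran fused at C4'–C5'. The target is (2R).

Assumption: the (4S,5R)-diphenyl-pybox antipode is taken to deliver the (R)-ether 9. The sense of induction is checked on the first run, and if it is opposite the equally available (4R,5S) ligand is used with nothing else changed.

**Step 1**
Reactants: 1 4-benzyloxy-3-hydroxybenzaldehyde
Product: 2 4-benzyloxy-3-(methoxymethoxy)benzaldehyde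
Conditions: MOMCl (1.3 equiv), iPr2NEt (1.5 equiv), CH2Cl2, 0 °C → rt
Reagents that add atoms: chloromethyl methyl ether (MOMCl), COCCl
Why: Base-mediated O-alkylation of the single free phenol with MOMCl (acetal protection), an acetal being chosen for O3' because it cannot wander to the adjacent O4' phenoxide of steps 7 and 8 in the way a silyl group would.

**Step 2**
Reactants: 2 4-benzyloxy-3-(methoxymethoxy)benzaldehyde; 3 ethynylmagnesium bromide
Product: 5 rac-1-[4-benzyloxy-3-(methoxymethoxy)phenyl]prop-2-yn-1-ol, via bromomagnesium alkoxide 4 (not isolated)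
Conditions: 3 (0.5 M in THF, 1.3 equiv), THF, 0 °C; then sat. aq NH4Cl
Reagents that add atoms: none
Why: Grignard 1,2-addition of the acetylide to the aldehyde installs C3 and C4, and a racemic carbinol is all that is needed because step 5 is stereoconvergent.

**Step 3**
Reactants: 5 rac-1-[4-benzyloxy-3-(methoxymethoxy)phenyl]prop-2-yn-1-ol
Product: 6 rac-1-[4-benzyloxy-3-(methoxymethoxy)phenyl]prop-2-yn-1-yl tert-butyl carbonate
Conditions: Boc2O (1.2 equiv), DMAP (10 mol%), CH2Cl2, 0 °C → rt; Et3N-deactivated silica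
Reagents that add atoms: di-tert-butyl dicarbonate (Boc2O), CC(C)(C)OC(=O)OC(=O)OC(C)(C)C
Why: DMAP-catalysed carbonate formation with Boc2O gives a leaving group that breaks down to CO2 and non-nucleophilic tert-butoxide, so that no competing O-nucleophile is released in step 5.

**Step 4**
Reactants: 7 resorcinol
Product: 8 3-(triisopropylsilyloxy)phenol
Conditions: 7 (3 equiv), TIPSCl (1 equiv), imidazole (1.2 equiv), DMF, 0 °C → rt
Reagents that add atoms: chlorotriisopropylsilane (TIPSCl), CC(C)[Si](Cl)(C(C)C)C(C)C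
Why: Statistical monosilylation of the symmetric diphenol (silyl ether formation) is steered to the monoether by an excess of cheap resorcinol, which is washed out with water.

**Step 5**
Reactants: 6 rac-1-[4-benzyloxy-3-(methoxymethoxy)phenyl]prop-2-yn-1-yl tert-butyl carbonate; 8 3-(triisopropylsilyloxy)phenol
Product: 9 (R)-1-[4-benzyloxy-3-(methoxymethoxy)phenyl]prop-2-yn-1-yl 3-(triisopropylsilyloxy)phenyl ether
Conditions: CuOTf·0.5C6H6 (5 mol%), 2,6-bis[(4S,5R)-4,5-diphenyl-4,5-dihydro-1,3-oxazol-2-yl]pyridine (10 mol%), iPr2NEt (20 mol%), CH2Cl2, −20 °C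
Reagents that add atoms: none
Why: Copper-catalysed enantioselective propargylic etherification of a propargylic carbonate with a phenol, in which both enantiomers of 6 collapse through the copper acetylide to one planar copper allenylidene and the phenol oxygen attacks its gamma carbon on the face left open by the phenyl groups of the pybox ligand, which forms C2–O1 and sets C2 as (R).

**Step 6**
Reactants: 9 (R)-1-[4-benzyloxy-3-(methoxymethoxy)phenyl]prop-2-yn-1-yl 3-(triisopropylsilyloxy)phenyl ether
Product: 10 (2R)-2-[4-benzyloxy-3-(methoxymethoxy)phenyl]-7-(triisopropylsilyloxy)-2H-chromene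
Conditions: Ph3PAuNTf2 (3 mol%), 4 Å MS, CH2Cl2, 0 °C, dark; filtration through Et3N-washed silica, used at once
Reagents that add atoms: none
Why: The cationic monovalent gold of Ph3PAuNTf2 binds the terminal alkyne of 9 as a π-acid, C4a of ring A adds to the terminal carbon anti to gold, and rearomatisation followed by protodeauration of the vinylgold species releases 10 and the catalyst. This is the known gold-catalysed intramolecular hydroarylation of aryl propargyl ethers to 2H-chromenes, an alkyne Friedel–Crafts reaction. Ring C closes in the 6-endo-dig mode with formation of C4–C4a, the 5-exo-dig path to a 3-methylenedihydrobenzofuran being disfavoured for terminal propargyl ethers of donor-substituted arenes. No stereocentre is created and none of the four bonds at C2 is touched, so the (R) configuration set in step 5 is carried through. The site selectivity needed is C4a over C8, the carbon flanked by O1 and O7, and it is secured by the para-donor effect of O7 together with the bulk of its TIPS group, while ring B could only close a strained 5-endo ring. Heterolysis of the benzylic–propargylic C2–O1 bond and light-driven electrocyclic opening of 10 are held back by the low temperature, the sieves (no adventitious HNTf2), the exclusion of light and the immediate use in step 7.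

**Step 7**
Reactants: 10 (2R)-2-[4-benzyloxy-3-(methoxymethoxy)phenyl]-7-(triisopropylsilyloxy)-2H-chromene
Product: 11 2-(methoxymethoxy)-4-[(2R)-7-(triisopropylsilyloxy)chroman-2-yl]phenol
Conditions: H2 (1 atm), 10% Pd/C, EtOAc, rt, dark
Reagents that add atoms: none
Why: Heterogeneous catalytic hydrogenation saturates the cis-styrenyl C3=C4 bond and hydrogenolyses the O4' benzyl ether in one operation, the fast alkene uptake removing both the allylic activation of C2–O1 and the ring-opening channel of the chromene, while the flavan C2–O1 bond, MOM and TIPS are known to survive neutral Pd/C.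

**Step 8**
Reactants: 11 2-(methoxymethoxy)-4-[(2R)-7-(triisopropylsilyloxy)chroman-2-yl]phenol; 12 3-chloro-3-methylbut-1-yne
Product: 13 (2R)-2-[3-(methoxymethoxy)-4-(2-methylbut-3-yn-2-yloxy)phenyl]-7-(triisopropylsilyloxy)chromane
Conditions: 12 (1.5 equiv), CuCl2·2H2O (1 mol%), DBU (1.3 equiv), MeCN, 0 °C
Reagents that add atoms: none
Why: Copper-catalysed O-alkylation of a phenol with a tertiary propargylic chloride proceeds at 0 °C, cold enough that the 4'-phenoxide is captured before it can expel O1 to a para-quinone methide and that DBU leaves the aryl TIPS ether alone.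

**Step 9**
Reactants: 13 (2R)-2-[3-(methoxymethoxy)-4-(2-methylbut-3-yn-2-yloxy)phenyl]-7-(triisopropylsilyloxy)chromane
Product: 15 (2R)-2-[8-(methoxymethoxy)-2,2-dimethyl-2H-chromen-6-yl]-7-(triisopropylsilyloxy)chromane, via ortho-allenylphenol 14 (not isolated)
Conditions: o-xylene, 140 °C, Ar
Reagents that add atoms: none
Why: The thermal aromatic propargyl Claisen rearrangement can only reach C5' because C3' is occupied, and enolisation to 14, 1,5-hydrogen shift and oxa-6π electrocyclisation then close ring D in the classical 2,2-dimethylchromene synthesis without touching C2.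

**Step 10**
Reactants: 15 (2R)-2-[8-(methoxymethoxy)-2,2-dimethyl-2H-chromen-6-yl]-7-(triisopropylsilyloxy)chromane
Product: 16 2,2-dimethyl-6-[(2R)-7-(triisopropylsilyloxy)chroman-2-yl]-2H-chromen-8-ol
Conditions: NaHSO4·SiO2, CH2Cl2, rt
Reagents that add atoms: none
Why: Acid-catalysed acetal hydrolysis on silica-supported NaHSO4 is selective for phenolic MOM ethers at room temperature, conditions under which the acid-stable aryl TIPS ether, the chromene alkene and the C2–O1 bond should persist.

**Step 11**
Reactants: 17 2-methylbut-3-en-2-ol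
Product: 19 tert-butyl 2-methylbut-3-en-2-yl carbonate, via lithium alkoxide 18 (not isolated)
Conditions: n-BuLi (1.0 equiv), THF, −78 → 0 °C; Boc2O (1.0 equiv), 0 °C → rt; aq work-up
Reagents that add atoms: di-tert-butyl dicarbonate (Boc2O), CC(C)(C)OC(=O)OC(=O)OC(C)(C)C
Why: Acylation of the pre-formed tertiary lithium alkoxide with Boc2O is the standard way to the mixed carbonate of this hindered allylic alcohol.

**Step 12**
Reactants: 16 2,2-dimethyl-6-[(2R)-7-(triisopropylsilyloxy)chroman-2-yl]-2H-chromen-8-ol; 19 tert-butyl 2-methylbut-3-en-2-yl carbonate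
Product: 20 (2R)-2-[2,2-dimethyl-8-(2-methylbut-3-en-2-yloxy)-2H-chromen-6-yl]-7-(triisopropylsilyloxy)chromane
Conditions: 19 (1.5 equiv), Pd(PPh3)4 (3 mol%), THF, 0 °C; short silica plug to remove palladium
Reagents that add atoms: none
Why: In this Tsuji–Trost O-allylation zerovalent palladium ionises 19 with loss of CO2, the tert-butoxide released deprotonates O3'–H, and the phenoxide attacks the 1,1-dimethyl-π-allyl complex at its tertiary terminus under kinetic control at low temperature to give the branched ether.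

**Step 13**
Reactants: 20 (2R)-2-[2,2-dimethyl-8-(2-methylbut-3-en-2-yloxy)-2H-chromen-6-yl]-7-(triisopropylsilyloxy)chromane
Product: 22 2,2-dimethyl-7-(3-methylbut-2-enyl)-6-[(2R)-7-(triisopropylsilyloxy)chroman-2-yl]-2H-chromen-8-ol, via ortho-dienone 21 (not isolated)
Conditions: PhMe, 110–120 °C (sealed tube), Ar
Reagents that add atoms: none
Why: The aromatic Claisen rearrangement ([3,3]) delivers the allyl terminus to C2', the only ortho carbon of O3' that bears hydrogen, with allylic inversion turning the 1,1-dimethylallyl group into the prenyl group, and tautomerisation of dienone 21 makes the step irreversible.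

**Step 14**
Reactants: 22 2,2-dimethyl-7-(3-methylbut-2-enyl)-6-[(2R)-7-(triisopropylsilyloxy)chroman-2-yl]-2H-chromen-8-ol
Product: 23 (2R)-2-[8-hydroxy-2,2-dimethyl-7-(3-methylbut-2-enyl)-2H-chromen-6-yl]chroman-7-ol (CNP0175270.2)
Conditions: Bu4NF (1.1 equiv), AcOH (1.1 equiv), THF, 0 °C
Reagents that add atoms: none
Why: Fluoride-induced cleavage of the aryl silyl ether, buffered with acetic acid, frees O7 without any acid that could cyclise the ortho-prenylphenol or open ring C.

**Compound list**
1 | 4-benzyloxy-3-hydroxybenzaldehyde | O=Cc1ccc(OCc2ccccc2)c(O)c1 | starting material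
2 | 4-benzyloxy-3-(methoxymethoxy)benzaldehyde | COCOc1cc(C=O)ccc1OCc1ccccc1 | intermediate
3 | ethynylmagnesium bromide | C#C[Mg]Br | starting material
4 | bromomagnesium 1-[4-benzyloxy-3-(methoxymethoxy)phenyl]prop-2-yn-1-olate (racemic, not isolated) | COCOc1cc(ccc1OCc1ccccc1)C(O[Mg]Br)C#C | intermediate
5 | rac-1-[4-benzyloxy-3-(methoxymethoxy)phenyl]prop-2-yn-1-ol | COCOc1cc(ccc1OCc1ccccc1)C(O)C#C | intermediate
6 | rac-1-[4-benzyloxy-3-(methoxymethoxy)phenyl]prop-2-yn-1-yl tert-butyl carbonate | COCOc1cc(ccc1OCc1ccccc1)C(OC(=O)OC(C)(C)C)C#C | intermediate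
7 | resorcinol | Oc1cccc(O)c1 | starting material
8 | 3-(triisopropylsilyloxy)phenol | CC(C)[Si](C(C)C)(C(C)C)Oc1cccc(O)c1 | intermediate
9 | (R)-1-[4-benzyloxy-3-(methoxymethoxy)phenyl]prop-2-yn-1-yl 3-(triisopropylsilyloxy)phenyl ether | COCOc1cc(ccc1OCc1ccccc1)[C@H](Oc1cccc(O[Si](C(C)C)(C(C)C)C(C)C)c1)C#C | intermediate
10 | (2R)-2-[4-benzyloxy-3-(methoxymethoxy)phenyl]-7-(triisopropylsilyloxy)-2H-chromene | COCOc1cc(ccc1OCc1ccccc1)[C@H]1C=Cc2ccc(O[Si](C(C)C)(C(C)C)C(C)C)cc2O1 | intermediate
11 | 2-(methoxymethoxy)-4-[(2R)-7-(triisopropylsilyloxy)chroman-2-yl]phenol | COCOc1cc(ccc1O)[C@H]1CCc2ccc(O[Si](C(C)C)(C(C)C)C(C)C)cc2O1 | intermediate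
12 | 3-chloro-3-methylbut-1-yne | C#CC(C)(C)Cl | starting material
13 | (2R)-2-[3-(methoxymethoxy)-4-(2-methylbut-3-yn-2-yloxy)phenyl]-7-(triisopropylsilyloxy)chromane | COCOc1cc(ccc1OC(C)(C)C#C)[C@H]1CCc2ccc(O[Si](C(C)C)(C(C)C)C(C)C)cc2O1 | intermediate
14 | 2-(methoxymethoxy)-6-(3-methylbuta-1,2-dienyl)-4-[(2R)-7-(triisopropylsilyloxy)chroman-2-yl]phenol (not isolated) | COCOc1cc(cc(C=C=C(C)C)c1O)[C@H]1CCc2ccc(O[Si](C(C)C)(C(C)C)C(C)C)cc2O1 | intermediate
15 | (2R)-2-[8-(methoxymethoxy)-2,2-dimethyl-2H-chromen-6-yl]-7-(triisopropylsilyloxy)chromane | COCOc1cc(cc2C=CC(C)(C)Oc12)[C@H]1CCc2ccc(O[Si](C(C)C)(C(C)C)C(C)C)cc2O1 | intermediate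
16 | 2,2-dimethyl-6-[(2R)-7-(triisopropylsilyloxy)chroman-2-yl]-2H-chromen-8-ol | Oc1cc(cc2C=CC(C)(C)Oc12)[C@H]1CCc2ccc(O[Si](C(C)C)(C(C)C)C(C)C)cc2O1 | intermediate
17 | 2-methylbut-3-en-2-ol | C=CC(C)(C)O | starting material
18 | lithium 2-methylbut-3-en-2-olate (not isolated) | C=CC(C)(C)[O-].[Li+] | intermediate
19 | tert-butyl 2-methylbut-3-en-2-yl carbonate | C=CC(C)(C)OC(=O)OC(C)(C)C | intermediate
20 | (2R)-2-[2,2-dimethyl-8-(2-methylbut-3-en-2-yloxy)-2H-chromen-6-yl]-7-(triisopropylsilyloxy)chromane | C=CC(C)(C)Oc1cc(cc2C=CC(C)(C)Oc12)[C@H]1CCc2ccc(O[Si](C(C)C)(C(C)C)C(C)C)cc2O1 | intermediate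
21 | 2,2-dimethyl-7-(3-methylbut-2-enyl)-6-[(2R)-7-(triisopropylsilyloxy)chroman-2-yl]-2H-chromen-8(7H)-one (C7 unassigned, not isolated) | O=C1C(CC=C(C)C)C([C@H]3CCc4ccc(O[Si](C(C)C)(C(C)C)C(C)C)cc4O3)=CC2=C1OC(C)(C)C=C2 | intermediate
22 | 2,2-dimethyl-7-(3-methylbut-2-enyl)-6-[(2R)-7-(triisopropylsilyloxy)chroman-2-yl]-2H-chromen-8-ol | CC(C)=CCc1c([C@H]2CCc3ccc(O[Si](C(C)C)(C(C)C)C(C)C)cc3O2)cc2c(c1O)OC(C)(C)C=C2 | intermediate
23 | (2R)-2-[8-hydroxy-2,2-dimethyl-7-(3-methylbut-2-enyl)-2H-chromen-6-yl]chroman-7-ol | CC(C)=CCc1c([C@H]2CCc3ccc(O)cc3O2)cc2c(c1O)OC(C)(C)C=C2 | target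

**Total step count:** 14. **Longest linear sequence:** 12 (steps 1–3, 5–10, 12–14).

**Steps most likely to fail**

**Step 6.**
- **What may go wrong:** The Lewis-acidic gold cation may ionise the C2–O1 bond, which is benzylic, propargylic and supported by the para O4' donor. This would erode enantiopurity or expel the phenol. Part of the material may also close at C8 instead of C4a.
- **Fallback:** It sets out from 6 and returns at 11.
  - 4-Bromoresorcinol is monosilylated at its less hindered oxygen (TIPSCl, imidazole, DMF) to 2-bromo-5-(triisopropylsilyloxy)phenol F1.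
  - F1 is coupled with 6 under the conditions of step 5 to give (R)-1-[4-benzyloxy-3-(methoxymethoxy)phenyl]prop-2-yn-1-yl 2-bromo-5-(triisopropylsilyloxy)phenyl ether F2.
  - Semihydrogenation (H2, Pd/CaCO3 poisoned with Pb(OAc)2, quinoline, EtOAc) gives the (R)-1-arylallyl 2-bromoaryl ether F3.
  - 9-BBN-H in THF adds to the terminal alkene to give the primary B-alkyl-9-BBN adduct F4.
  - Intramolecular B-alkyl Suzuki–Miyaura coupling (PdCl2(dppf), K3PO4, aq DMF/THF, 50 °C) forms C4–C4a at the carbon that carried bromine. The product is (2R)-2-[4-benzyloxy-3-(methoxymethoxy)phenyl]-7-(triisopropylsilyloxy)chromane F5.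
  - Hydrogenolysis of F5 (H2, Pd/C, EtOAc) gives 11.
  - This path uses no π-acid and passes through no flavene, and the halogen fixes the regiochemistry.

**Step 5.**
- **What may go wrong:** The electron-rich carbonate may react by an uncatalysed ionisation pathway beside the ligand-controlled one, which would lower the enantiomeric purity. Carbon alkylation of the phenol ring may also compete with O-attack.
- **Fallback:** It sets out from 5 and returns at 9.
  - Kinetic resolution of 5 with immobilised Candida antarctica lipase B and vinyl acetate in hexane should acylate the (R)-alcohol, following the empirical rule for secondary carbinols with aryl as the large group.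
  - This leaves (S)-1-[4-benzyloxy-3-(methoxymethoxy)phenyl]prop-2-yn-1-ol F6. It is separated from (R)-1-[4-benzyloxy-3-(methoxymethoxy)phenyl]prop-2-yn-1-yl acetate F7.
  - Mitsunobu etherification of F6 with 8 (PPh3, DIAD, PhMe, −20 → 0 °C) proceeds with inversion at C2 to give 9.

**Step 13.**
- **What may go wrong:** The tertiary allyl ether may fragment with loss of isoprene back to the phenol. It may also drift to the linear ether faster than the [3,3] shift reaches the hindered C2' next to the flavanyl group.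
- **Fallback:** It sets out from 16 and returns at 22.
  - O-Allylation (allyl bromide, K2CO3, acetone) gives (2R)-2-[8-(allyloxy)-2,2-dimethyl-2H-chromen-6-yl]-7-(triisopropylsilyloxy)chromane F8, which has a primary C–O bond that cannot fragment in this way.
  - Aromatic Claisen rearrangement (N,N-diethylaniline, 190 °C) gives 7-allyl-2,2-dimethyl-6-[(2R)-7-(triisopropylsilyloxy)chroman-2-yl]-2H-chromen-8-ol F9.
  - Cross-metathesis with 2-methylbut-2-ene (second-generation Grubbs catalyst, CH2Cl2, 40 °C) converts the allyl group into the prenyl group of 22. The hindered chromene alkene should remain a spectator.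

**Further compounds**
F1 | step 6 | 2-bromo-5-(triisopropylsilyloxy)phenol | Oc1cc(O[Si](C(C)C)(C(C)C)C(C)C)ccc1Br
F2 | step 6 | (R)-1-[4-benzyloxy-3-(methoxymethoxy)phenyl]prop-2-yn-1-yl 2-bromo-5-(triisopropylsilyloxy)phenyl ether | COCOc1cc(ccc1OCc1ccccc1)[C@H](Oc1cc(O[Si](C(C)C)(C(C)C)C(C)C)ccc1Br)C#C
F3 | step 6 | (R)-1-[4-benzyloxy-3-(methoxymethoxy)phenyl]prop-2-en-1-yl 2-bromo-5-(triisopropylsilyloxy)phenyl ether | COCOc1cc(ccc1OCc1ccccc1)[C@H](Oc1cc(O[Si](C(C)C)(C(C)C)C(C)C)ccc1Br)C=C
F4 | step 6 | 9-{(3R)-3-[4-benzyloxy-3-(methoxymethoxy)phenyl]-3-[2-bromo-5-(triisopropylsilyloxy)phenoxy]propyl}-9-borabicyclo[3.3.1]nonane | COCOc1cc(ccc1OCc1ccccc1)[C@H](Oc1cc(O[Si](C(C)C)(C(C)C)C(C)C)ccc1Br)CCB1C2CCCC1CCC2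
F5 | step 6 | (2R)-2-[4-benzyloxy-3-(methoxymethoxy)phenyl]-7-(triisopropylsilyloxy)chromane | COCOc1cc(ccc1OCc1ccccc1)[C@H]1CCc2ccc(O[Si](C(C)C)(C(C)C)C(C)C)cc2O1
F6 | step 5 | (S)-1-[4-benzyloxy-3-(methoxymethoxy)phenyl]prop-2-yn-1-ol | COCOc1cc(ccc1OCc1ccccc1)[C@@H](O)C#C
F7 | step 5 | (R)-1-[4-benzyloxy-3-(methoxymethoxy)phenyl]prop-2-yn-1-yl acetate | COCOc1cc(ccc1OCc1ccccc1)[C@H](OC(C)=O)C#C
F8 | step 13 | (2R)-2-[8-(allyloxy)-2,2-dimethyl-2H-chromen-6-yl]-7-(triisopropylsilyloxy)chromane | C=CCOc1cc(cc2C=CC(C)(C)Oc12)[C@H]1CCc2ccc(O[Si](C(C)C)(C(C)C)C(C)C)cc2O1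
F9 | step 13 | 7-allyl-2,2-dimethyl-6-[(2R)-7-(triisopropylsilyloxy)chroman-2-yl]-2H-chromen-8-ol | C=CCc1c([C@H]2CCc3ccc(O[Si](C(C)C)(C(C)C)C(C)C)cc3O2)cc2c(c1O)OC(C)(C)C=C2
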